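**Plan**

- Cuts: (a) O1–C2 and C4–C4a of ring C together, giving a symmetric ring A phenol and a 2-arylacrolein that carries ring B and C2–C3–C4; (b) the two C–H bonds at C3/C4, back to an isoflav-3-ene; (c) the C6–prenyl bond, by retro-Claisen to a 7-O ether; (d) C8–H, back to a C8 methyl ester that is removed last.
- Forward: the ring B enal is made by Suzuki coupling; ring C is closed onto ring A in one operation (boron-templated ortho-condensation, then oxa-6π-electrocyclization of an ortho-quinone methide); then asymmetric hydrogenation, O-propargylation/Lindlar/Claisen for the prenyl group, and saponification–decarboxylation.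
- Enabling feature: in ring A, C4a lies ortho to O1 and is activated by the 5-OMe and the para 7-OH, so O1–C8a–C4a is a 1,3-O,C-bisnucleophile for the three-carbon enal C2–C3(aryl)–C4. A C8 ester on the carbon between the two hydroxyls makes the phenol symmetric, so ring C can close in one way only, and it later leaves C6 as the only Claisen terminus.
- Stereochemistry: the single stereocentre C3 (R) is set by iridium-catalysed asymmetric hydrogenation of the C3=C4 alkene that the key step creates; no later step can epimerize it.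

Key step: step 5

**Route**

Step 1
Reactants: 1 methyl 2,4,6-trihydroxybenzoate
Product: 2 methyl 2,6-dihydroxy-4-methoxybenzoate
Conditions: Me2SO4 (1.0 equiv), K2CO3 (1.1 equiv), acetone, 0 °C → rt
Reagents that add atoms: dimethyl sulfate, COS(=O)(=O)OC
Why: Williamson-type O-methylation, in which the 4-hydroxyl is the only one not hydrogen-bonded to the ester and is the most acidic (para to the ester), so one equivalent of methylating agent should take it first and leave the two chelated ortho hydroxyls free.

Step 2
Reactants: 3 4-bromo-3-methoxyphenol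
Product: 4 4-bromo-3-methoxyphenyl pivalate
Conditions: PivCl, Et3N, DMAP (cat.), CH2Cl2, 0 °C → rt
Reagents that add atoms: pivaloyl chloride, CC(C)(C)C(=O)Cl
Why: DMAP-catalysed O-acylation of a phenol; the pivalate masks the ring B hydroxyl, keeps it away from boron in step 5, lowers the nucleophilicity of ring B, and is cleaved by the base used in the last step.

Step 3
Reactants: 4 4-bromo-3-methoxyphenyl pivalate
Product: 5 3-methoxy-4-(4,4,5,5-tetramethyl-1,3,2-dioxaborolan-2-yl)phenyl pivalate
Conditions: B2pin2, Pd(dppf)Cl2 (3 mol %), KOAc, 1,4-dioxane, 85 °C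
Reagents that add atoms: bis(pinacolato)diboron, CC1(C)OB(OC1(C)C)B1OC(C)(C)C(C)(C)O1
Why: Miyaura borylation of an aryl bromide, with potassium acetate as a base mild enough to leave the aryl pivalate intact.

Step 4
Reactants: 5 3-methoxy-4-(4,4,5,5-tetramethyl-1,3,2-dioxaborolan-2-yl)phenyl pivalate; 6 2-bromo-3,3-diethoxyprop-1-ene
Product: 8 3-methoxy-4-(3-oxoprop-1-en-2-yl)phenyl pivalate, via diethyl acetal 7 (not isolated)
Conditions: Pd(dppf)Cl2 (3 mol %), K3PO4, 1,4-dioxane/H2O (5:1), 70 °C; then 1 M aq. HCl, THF, 0 °C → rt; the enal is used the same day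
Reagents that add atoms: water, O
Why: Suzuki–Miyaura coupling of the arylboronate with a 1,1-disubstituted vinyl bromide, followed by mild acetal hydrolysis; the acetal keeps the sensitive 2-arylacrolein masked during the basic coupling, and the pivalate tolerates phosphate base and dilute acid.

Step 5
Reactants: 2 methyl 2,6-dihydroxy-4-methoxybenzoate; 8 3-methoxy-4-(3-oxoprop-1-en-2-yl)phenyl pivalate; 9 phenylboronic acid
Product: 12 methyl 7-hydroxy-5-methoxy-3-[2-methoxy-4-(pivaloyloxy)phenyl]-2H-chromene-8-carboxylate, via benzodioxaborin 10 (not isolated), via ortho-quinone methide 11 (not isolated)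
Conditions: 2 (2 equiv), PhB(OH)2 (1.2 equiv), EtCO2H (0.3 equiv), toluene, reflux (Dean–Stark), 8 added over 2 h
Reagents that add atoms: none
Why: Phenylboronic acid esterifies one hydroxyl of 2 and, with the aldehyde of 8 bound at boron, delivers the carbonyl carbon to the adjacent free ring carbon through a six-membered transition state (ortho-specific hydroxyalkylation), which forms the C4–C4a bond and closes the 2-phenyl-4H-1,3,2-benzodioxaborin 10 as a temporary ring; on heating, 10 loses phenylboron oxide in a retro-[4+2] process to give the vinyl ortho-quinone methide 11, whose thermal disrotatory oxa-6π-electrocyclization forms the O1–C2 bond and re-aromatizes ring A. The closest known reaction type is the phenylboronic acid-mediated chromenylation of phenols with α,β-unsaturated aldehydes by way of benzodioxaborins. Ring C is therefore closed by a pericyclic 6π-electrocyclization of a 1-oxatriene and not by an ionic exo or endo closure, while the temporary dioxaborin ring is closed by boronate condensation. No stereocentre is created, because C3 becomes an sp2 carbon of the new C3=C4 alkene, which is the prochiral handle for step 6. Three selectivities are needed: the site on ring A is secured by the symmetry of 2 (its two hydroxyls and its two free ring carbons are equivalent and the ester occupies the carbon between the hydroxyls, so only one constitutional isomer can arise); attack at the carbonyl carbon instead of conjugate attack at the unsubstituted terminus is secured by the boron tether (six-membered against eight-membered transition state); and single annulation is favoured by the excess of 2 and by the remaining hydroxyl of 12 being held in the hydrogen bond to the ester carbonyl. Ring B does not compete, since it has no free hydroxyl to bind boron and is deactivated by the pivalate.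

Step 6
Reactants: 12 methyl 7-hydroxy-5-methoxy-3-[2-methoxy-4-(pivaloyloxy)phenyl]-2H-chromene-8-carboxylate
Product: 13 methyl (3R)-7-hydroxy-5-methoxy-3-[2-methoxy-4-(pivaloyloxy)phenyl]-3,4-dihydro-2H-chromene-8-carboxylate
Conditions: H2 (50 bar), [Ir(cod)((S)-tBu-PHOX)][B(3,5-(CF3)2C6H3)4] (2 mol %), CH2Cl2, rt
Reagents that add atoms: none
Why: Iridium-catalysed asymmetric hydrogenation of an unfunctionalized trisubstituted alkene of the 3-aryl-2H-chromene class with a cationic Ir–P,N complex, in which the chiral pocket selects the alkene face and so sets C3 (the ligand antipode that gives 3R is to be fixed by a test run with both); the step is placed before the prenyl group is introduced because that alkene would not survive it.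

Step 7
Reactants: 13 methyl (3R)-7-hydroxy-5-methoxy-3-[2-methoxy-4-(pivaloyloxy)phenyl]-3,4-dihydro-2H-chromene-8-carboxylate; 14 3-chloro-3-methylbut-1-yne
Product: 15 methyl (3R)-5-methoxy-3-[2-methoxy-4-(pivaloyloxy)phenyl]-7-[(2-methylbut-3-yn-2-yl)oxy]-3,4-dihydro-2H-chromene-8-carboxylate
Conditions: DBU, CuCl2·2H2O (1 mol %), MeCN, 0 °C
Reagents that add atoms: none
Why: Copper-catalysed propargylic etherification of a phenol with a tertiary propargylic chloride (by way of a copper allenylidene), in which DBU deprotonates the 7-hydroxyl, the only free hydroxyl, and the cold, non-nucleophilic conditions spare both esters.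

Step 8
Reactants: 15 methyl (3R)-5-methoxy-3-[2-methoxy-4-(pivaloyloxy)phenyl]-7-[(2-methylbut-3-yn-2-yl)oxy]-3,4-dihydro-2H-chromene-8-carboxylate
Product: 17 methyl (3R)-7-hydroxy-5-methoxy-3-[2-methoxy-4-(pivaloyloxy)phenyl]-6-(3-methylbut-2-en-1-yl)-3,4-dihydro-2H-chromene-8-carboxylate, via 1,1-dimethylallyl ether 16 (not isolated)
Conditions: H2 (1 atm), Pd/CaCO3 (Pb-poisoned, Lindlar catalyst), quinoline, toluene, rt; filter; then 120 °C (sealed)
Reagents that add atoms: none
Why: Lindlar semi-hydrogenation of the terminal alkyne followed by aromatic Claisen [3,3] rearrangement, in which C6 is the only free ortho position of O7 (C8 carries the ester), so the 1,1-dimethylallyl group should arrive at C6 with allylic inversion as the prenyl group while C3 is untouched.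

Step 9
Reactants: 17 methyl (3R)-7-hydroxy-5-methoxy-3-[2-methoxy-4-(pivaloyloxy)phenyl]-6-(3-methylbut-2-en-1-yl)-3,4-dihydro-2H-chromene-8-carboxylate
Product: 19 (3R)-3-(4-hydroxy-2-methoxyphenyl)-5-methoxy-6-(3-methylbut-2-en-1-yl)-3,4-dihydro-2H-chromen-7-ol, via carboxylic acid 18 (not isolated)
Conditions: KOH (10 equiv), MeOH/H2O (3:1), reflux, Ar; then 1 M HCl to pH 4, 40 °C
Reagents that add atoms: none
Why: Saponification of the methyl ester and the pivalate, followed by protodecarboxylation of the resulting 2,4,6-trioxygenated benzoic acid (ipso-protonation is eased by the ortho and para oxygens, as in the hydrolysis–decarboxylation of resorcylate esters); the aryl methyl ethers, the prenyl alkene and the non-enolizable C3 centre should survive base and brief mild acid.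

**Compound list**

1 | methyl 2,4,6-trihydroxybenzoate | COC(=O)c1c(O)cc(O)cc1O | starting material
2 | methyl 2,6-dihydroxy-4-methoxybenzoate | COC(=O)c1c(O)cc(OC)cc1O | intermediate
3 | 4-bromo-3-methoxyphenol | COc1cc(O)ccc1Br | starting material
4 | 4-bromo-3-methoxyphenyl pivalate | COc1cc(OC(=O)C(C)(C)C)ccc1Br | intermediate
5 | 3-methoxy-4-(4,4,5,5-tetramethyl-1,3,2-dioxaborolan-2-yl)phenyl pivalate | COc1cc(OC(=O)C(C)(C)C)ccc1B1OC(C)(C)C(C)(C)O1 | intermediate
6 | 2-bromo-3,3-diethoxyprop-1-ene (2-bromoacrolein diethyl acetal) | C=C(Br)C(OCC)OCC | starting material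
7 | 4-(3,3-diethoxyprop-1-en-2-yl)-3-methoxyphenyl pivalate | CCOC(OCC)C(=C)c1ccc(OC(=O)C(C)(C)C)cc1OC | intermediate
8 | 3-methoxy-4-(3-oxoprop-1-en-2-yl)phenyl pivalate (the 2-arylacrolein) | COc1cc(OC(=O)C(C)(C)C)ccc1C(=C)C=O | intermediate
9 | phenylboronic acid | OB(O)c1ccccc1 | starting material
10 | methyl 7-hydroxy-5-methoxy-4-{1-[2-methoxy-4-(pivaloyloxy)phenyl]ethenyl}-2-phenyl-4H-1,3,2-benzodioxaborinine-8-carboxylate (racemic) | COC(=O)c1c(O)cc(OC)c2c1OB(c1ccccc1)OC2C(=C)c1ccc(OC(=O)C(C)(C)C)cc1OC | intermediate
11 | methyl 2-hydroxy-4-methoxy-5-{2-[2-methoxy-4-(pivaloyloxy)phenyl]prop-2-en-1-ylidene}-6-oxocyclohexa-1,3-diene-1-carboxylate (ortho-quinone methide) | COC(=O)C1=C(O)C=C(OC)C(=CC(=C)c2ccc(OC(=O)C(C)(C)C)cc2OC)C1=O | intermediate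
12 | methyl 7-hydroxy-5-methoxy-3-[2-methoxy-4-(pivaloyloxy)phenyl]-2H-chromene-8-carboxylate | COC(=O)c1c(O)cc(OC)c2c1OCC(=C2)c1ccc(OC(=O)C(C)(C)C)cc1OC | intermediate
13 | methyl (3R)-7-hydroxy-5-methoxy-3-[2-methoxy-4-(pivaloyloxy)phenyl]-3,4-dihydro-2H-chromene-8-carboxylate | COc1cc(OC(=O)C(C)(C)C)ccc1[C@@H]1COc2c(C(=O)OC)c(O)cc(OC)c2C1 | intermediate
14 | 3-chloro-3-methylbut-1-yne | CC(C)(Cl)C#C | starting material
15 | methyl (3R)-5-methoxy-3-[2-methoxy-4-(pivaloyloxy)phenyl]-7-[(2-methylbut-3-yn-2-yl)oxy]-3,4-dihydro-2H-chromene-8-carboxylate | COc1cc(OC(=O)C(C)(C)C)ccc1[C@@H]1COc2c(C(=O)OC)c(OC(C)(C)C#C)cc(OC)c2C1 | intermediate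
16 | methyl (3R)-5-methoxy-3-[2-methoxy-4-(pivaloyloxy)phenyl]-7-[(2-methylbut-3-en-2-yl)oxy]-3,4-dihydro-2H-chromene-8-carboxylate | COc1cc(OC(=O)C(C)(C)C)ccc1[C@@H]1COc2c(C(=O)OC)c(OC(C)(C)C=C)cc(OC)c2C1 | intermediate
17 | methyl (3R)-7-hydroxy-5-methoxy-3-[2-methoxy-4-(pivaloyloxy)phenyl]-6-(3-methylbut-2-en-1-yl)-3,4-dihydro-2H-chromene-8-carboxylate | COc1cc(OC(=O)C(C)(C)C)ccc1[C@@H]1COc2c(C(=O)OC)c(O)c(CC=C(C)C)c(OC)c2C1 | intermediate
18 | (3R)-7-hydroxy-3-(4-hydroxy-2-methoxyphenyl)-5-methoxy-6-(3-methylbut-2-en-1-yl)-3,4-dihydro-2H-chromene-8-carboxylic acid | COc1cc(O)ccc1[C@@H]1COc2c(C(=O)O)c(O)c(CC=C(C)C)c(OC)c2C1 | intermediate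
19 | (3R)-3-(4-hydroxy-2-methoxyphenyl)-5-methoxy-6-(3-methylbut-2-en-1-yl)-3,4-dihydro-2H-chromen-7-ol | COc1cc(O)ccc1[C@@H]1COc2cc(O)c(CC=C(C)C)c(OC)c2C1 | target

**Step count and risks**

Total step count: 9. Longest linear sequence: 8 steps (3 → 19, steps 2 to 9).

Steps most likely to fail:

Step 5. Process at risk: conjugate Friedel–Crafts attack of ring A on the unsubstituted terminus of 8, and self-condensation of 8 at reflux, may outrun the boron-templated attack at the carbonyl carbon. The fallback sets out from 2 and 8 and returns at 13. It adopts the conjugate pathway as the ring-forming event, so that the ring carbon bonds to the CH2 terminus and the phenolic oxygen to the carbonyl carbon. Diphenyl phosphate (10 mol %) in CH2Cl2 at rt should give, by Friedel–Crafts conjugate addition and hemiacetalization, the lactol methyl 2,7-dihydroxy-5-methoxy-3-[2-methoxy-4-(pivaloyloxy)phenyl]-3,4-dihydro-2H-chromene-8-carboxylate F1. TsOH (cat.) in toluene at 80 °C over 4 Å molecular sieves should dehydrate it to the cyclic enol ether methyl 7-hydroxy-5-methoxy-3-[2-methoxy-4-(pivaloyloxy)phenyl]-4H-chromene-8-carboxylate F2. Iridium-catalysed asymmetric hydrogenation under the conditions of step 6 (tBu-PHOX enantiomer as required for 3R from this alkene; 4H-chromenes are an established substrate class) should then give 13.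

Step 6. Process at risk: poor facial discrimination or stalled turnover on the hindered alkene flanked by the 5-methoxy and 2'-methoxy groups. The fallback sets out from 12 and returns at 13. It moves the stereo-defining event to a dynamic kinetic resolution at the ketone level. Hydroboration–oxidation of 12 (BH3·SMe2, THF; then NaBO3·4H2O) should give the racemic trans-isoflavan-4-ol methyl rac-(3R,4S)-4,7-dihydroxy-5-methoxy-3-[2-methoxy-4-(pivaloyloxy)phenyl]-3,4-dihydro-2H-chromene-8-carboxylate F3. MnO2 in CH2Cl2 should oxidize the benzylic alcohol to the isoflavanone methyl 7-hydroxy-5-methoxy-3-[2-methoxy-4-(pivaloyloxy)phenyl]-4-oxo-3,4-dihydro-2H-chromene-8-carboxylate F4. Asymmetric transfer hydrogenation of Noyori–Ikariya type (RuCl(p-cymene)[(R,R)-TsDPEN] or its antipode, HCO2H/Et3N, 40 °C) with dynamic kinetic resolution at the enolizable C3 is then followed in the same pot by ionization and reduction of the benzylic 4-hydroxyl, which is activated by the 5-methoxy and 7-hydroxy groups. This one-pot transfer hydrogenation/deoxygenation is known for isoflavanones and should give 13.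

Step 7. Process at risk: incomplete O-alkylation of the ester-chelated 7-hydroxyl by the tertiary propargylic electrophile, with competing elimination of 14 to the enyne. The fallback sets out from 13 and returns at 17. Allyl bromide, K2CO3, DMF at 60 °C should give methyl (3R)-7-(allyloxy)-5-methoxy-3-[2-methoxy-4-(pivaloyloxy)phenyl]-3,4-dihydro-2H-chromene-8-carboxylate F5. Aromatic Claisen rearrangement to the only free ortho carbon (Eu(fod)3 cat., CHCl3, 60 °C, or N,N-diethylaniline, 190 °C) should give methyl (3R)-6-allyl-7-hydroxy-5-methoxy-3-[2-methoxy-4-(pivaloyloxy)phenyl]-3,4-dihydro-2H-chromene-8-carboxylate F6. Cross-metathesis with 2-methylbut-2-ene (RuCl2(=CHPh)(PCy3)(H2IMes), second-generation Grubbs catalyst, CH2Cl2, 40 °C) should convert the allyl into the prenyl group and give 17.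

**Further compounds**

F1 | step 5 | methyl 2,7-dihydroxy-5-methoxy-3-[2-methoxy-4-(pivaloyloxy)phenyl]-3,4-dihydro-2H-chromene-8-carboxylate (racemic, mixture of lactol epimers) | COc1cc(OC(=O)C(C)(C)C)ccc1C1Cc2c(OC)cc(O)c(C(=O)OC)c2OC1O
F2 | step 5 | methyl 7-hydroxy-5-methoxy-3-[2-methoxy-4-(pivaloyloxy)phenyl]-4H-chromene-8-carboxylate | COc1cc(OC(=O)C(C)(C)C)ccc1C1=COc2c(C(=O)OC)c(O)cc(OC)c2C1
F3 | step 6 | methyl rac-(3R,4S)-4,7-dihydroxy-5-methoxy-3-[2-methoxy-4-(pivaloyloxy)phenyl]-3,4-dihydro-2H-chromene-8-carboxylate (trans, racemate, one enantiomer drawn) | COc1cc(OC(=O)C(C)(C)C)ccc1[C@@H]1COc2c(C(=O)OC)c(O)cc(OC)c2[C@H]1O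
F4 | step 6 | methyl 7-hydroxy-5-methoxy-3-[2-methoxy-4-(pivaloyloxy)phenyl]-4-oxo-3,4-dihydro-2H-chromene-8-carboxylate (racemic, C3 labile) | COc1cc(OC(=O)C(C)(C)C)ccc1C1COc2c(C(=O)OC)c(O)cc(OC)c2C1=O
F5 | step 7 | methyl (3R)-7-(allyloxy)-5-methoxy-3-[2-methoxy-4-(pivaloyloxy)phenyl]-3,4-dihydro-2H-chromene-8-carboxylate | COc1cc(OC(=O)C(C)(C)C)ccc1[C@@H]1COc2c(C(=O)OC)c(OCC=C)cc(OC)c2C1
F6 | step 7 | methyl (3R)-6-allyl-7-hydroxy-5-methoxy-3-[2-methoxy-4-(pivaloyloxy)phenyl]-3,4-dihydro-2H-chromene-8-carboxylate | COc1cc(OC(=O)C(C)(C)C)ccc1[C@@H]1COc2c(C(=O)OC)c(O)c(CC=C)c(OC)c2C1
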